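**Assumption:** the 4‑hydroxybenzoyl group sits on the tertiary oxygen exactly as drawn. Daucane numbering is used for the bicyclic compounds: C‑1 methyl‑bearing ring‑fusion carbon, C‑2/C‑3 ring CH2, C‑4 isopropyl carbinol carbon, C‑5 ring‑fusion CH, C‑6 CHOH, C‑7 CH2, C‑8 methyl‑bearing epoxide carbon, C‑9 epoxide CH, C‑10 CH2. The target is then (1R,4R,5S,6S,8R,9S).

## Retrosynthetic overview

1. Target ⇐ deprotection of a bicyclic epoxide whose cycloheptane ring and oxirane are cut together (C‑8–C‑9 and C‑8–O) to a sulfonium ylide and an aldehyde held on one cyclopentane.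
2. Aldehyde arm ⇐ ozonolysis of an allyl group; ylide ⇐ S‑phenylation of a phenyl sulfide.
3. Tertiary aryl ester ⇐ isopropyl Grignard addition to a cyclopentanone, the alkoxide trapped by the aroyl chloride.
4. Cyclopentanone with three stereocentres ⇐ asymmetric conjugate methylation of 3‑allylcyclopentenone with aldol trapping by 3‑(phenylsulfanyl)butanal.
5. Ring order: the five‑membered ring is bought (as 3‑ethoxycyclopentenone); the seven‑membered carbocycle and the epoxide close last, in one step.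

## Route

**Step 1**
Reactants: 1 3‑ethoxycyclopent‑2‑en‑1‑one; 2 allylmagnesium bromide
Product: 4 3‑(prop‑2‑en‑1‑yl)cyclopent‑2‑en‑1‑one, via bromomagnesium alkoxide adduct 3 (not isolated)
Conditions: CH2=CHCH2MgBr, THF, 0 °C; then 1 M HCl, 0 → 23 °C
Reagents that add atoms: water, O
Why: Stork–Danheiser enone transposition, in which 1,2‑addition to the vinylogous ester and acid hydrolysis of the enol ether with loss of water and ethanol give the 3‑substituted enone; no stereocentre is formed.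

**Step 2**
Reactants: 5 (E)‑but‑2‑enal; 6 benzenethiol
Product: 7 rac‑3‑(phenylsulfanyl)butanal
Conditions: Et3N (1 mol%), CH2Cl2, 0 °C
Reagents that add atoms: none
Why: Base‑catalysed thia‑Michael addition to the enal, made racemic on purpose because this carbon becomes the planar ylide carbon in step 7.

**Step 3**
Reactants: 4 3‑(prop‑2‑en‑1‑yl)cyclopent‑2‑en‑1‑one; 7 rac‑3‑(phenylsulfanyl)butanal
Product: 10 (2S,3R)‑3‑methyl‑2‑[(1S)‑3‑(phenylsulfanyl)‑1‑(triethylsilyloxy)butyl]‑3‑(prop‑2‑en‑1‑yl)cyclopentan‑1‑one (1:1 epimers at the sulfanyl carbon), via aluminium enolate 8 (not isolated), via aluminium aldolate 9 (not isolated)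
Conditions: Me3Al, Cu(OTf)2 (2 mol%), binaphthyl bis(1‑phenylethyl)phosphoramidite (4 mol%; the all‑like diastereomer, its enantiomer chosen for the 3R product), Et2O, −30 °C; then 7, −78 → −40 °C; then Et3SiOTf, −78 → 0 °C
Reagents that add atoms: trimethylaluminium, C[Al](C)C; triethylsilyl trifluoromethanesulfonate, CC[Si](CC)(CC)OS(=O)(=O)C(F)(F)F
Why: Copper‑catalysed asymmetric conjugate addition sets the quaternary carbon (R) by ligand control, and the regiodefined E‑enolate is trapped in a closed Zimmerman–Traxler aldol (anti aldol, aldehyde entering opposite the larger allyl group, giving 2S and 1′S) before O‑silylation.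

**Step 4**
Reactants: 10 silyloxy ketone from step 3; 11 4‑(benzyloxy)benzoyl chloride
Product: 13 (1R,2S,3R)‑3‑methyl‑2‑[(1S)‑3‑(phenylsulfanyl)‑1‑(triethylsilyloxy)butyl]‑1‑(propan‑2‑yl)‑3‑(prop‑2‑en‑1‑yl)cyclopentyl 4‑(benzyloxy)benzoate, via chloromagnesium alkoxide 12 (not isolated)
Conditions: iPrMgCl, LaCl3·2LiCl (0.3 equiv), THF, 0 °C; then 11, DMAP (0.2 equiv), 0 → 40 °C
Reagents that add atoms: isopropylmagnesium chloride, CC(C)[Mg]Cl
Why: Lanthanum‑promoted Grignard 1,2‑addition to the hindered, enolisable cyclopentanone occurs from the face opposite the C‑2 side chain (carbinol carbon R, oxygen cis to the side chain), and the magnesium alkoxide is acylated in the same flask.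

**Step 5**
Reactants: 13 sulfide ester from step 4
Product: 14 {(4S)‑4‑[(1S,2R,5R)‑2‑{[4‑(benzyloxy)benzoyl]oxy}‑5‑methyl‑2‑(propan‑2‑yl)‑5‑(prop‑2‑en‑1‑yl)cyclopentyl]‑4‑(triethylsilyloxy)butan‑2‑yl}diphenylsulfonium trifluoromethanesulfonate
Conditions: Ph2I+ TfO−, Cu(OAc)2 (5 mol%), chlorobenzene, 100 °C
Reagents that add atoms: diphenyliodonium trifluoromethanesulfonate, c1ccc(cc1)[I+]c1ccccc1.[O-]S(=O)(=O)C(F)(F)F
Why: Copper‑catalysed S‑arylation of a sulfide with a diaryliodonium salt gives an alkyldiphenylsulfonium salt whose only acidic α‑hydrogen is at the methyl‑bearing carbon; no core stereocentre is touched.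

**Step 6**
Reactants: 14 sulfonium salt from step 5
Product: 16 the same sulfonium triflate with a 2‑oxoethyl group in place of the allyl group, via ozonide 15 (not isolated)
Conditions: O3, CH2Cl2, −78 °C; then PPh3, −78 → 23 °C
Reagents that add atoms: ozone, [O-][O+]=O
Why: Ozonolysis of the only alkene with reductive work‑up gives the aldehyde, while the sulfonium centre, silyl ether, benzyl ether and ester are inert to ozone.

**Step 7** (key step: seven‑membered ring and epoxide)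
Reactants: 16 sulfonium aldehyde from step 6
Product: 19 (1R,4R,5S,6S,8R,9S)‑8,9‑epoxy‑6‑(triethylsilyloxy)daucan‑4‑yl 4‑(benzyloxy)benzoate, via sulfonium ylide 17 (not isolated), via betaine 18 (not isolated)
Conditions: LiN(SiMe3)2 (1.05 equiv), THF (0.005 M), −78 → 0 °C
Reagents that add atoms: none
Why: Proposed new method: deprotonation alpha to sulfur gives a disubstituted diphenylsulfonium ylide that adds to the aldehyde on the trans arm of the cyclopentane (C‑8–C‑9 bond, seven‑membered ring), and the betaine closes to the oxirane by anti displacement of Ph2S, with the ring forcing C‑7 and C‑10 cis on the oxirane and only the betaine with sulfur trans to the C‑6 silyloxy group able to reach the anti‑periplanar S–C–C–O geometry, so that oxygen should arrive on the α‑face (8R,9S); the closest known reactions are the intramolecular Corey–Chaykovsky epoxidation and epoxidations with diphenylsulfonium isopropylide.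

**Step 8**
Reactants: 19 benzyl ether from step 7
Product: 20 (1R,4R,5S,6S,8R,9S)‑8,9‑epoxy‑6‑(triethylsilyloxy)daucan‑4‑yl 4‑hydroxybenzoate
Conditions: H2 (1 atm), Pd/C (10 wt%), EtOAc, 23 °C
Reagents that add atoms: none
Why: Hydrogenolysis of the benzyl aryl ether, which leaves the non‑benzylic trisubstituted epoxide, the silyl ether and the ester intact under neutral conditions.

**Step 9**
Reactants: 20 silyl ether from step 8
Product: 21 (1R,4R,5S,6S,8R,9S)‑8,9‑epoxy‑6‑hydroxydaucan‑4‑yl 4‑hydroxybenzoate (target)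
Conditions: Bu4NF, AcOH (1:1), THF, 23 °C
Reagents that add atoms: none
Why: Buffered fluoride desilylation, kept non‑basic so that the aroyl group does not migrate from O‑4 to the freed O‑6 and the epoxide is not opened.

## Compound list

1 | 3‑ethoxycyclopent‑2‑en‑1‑one | CCOC1=CC(=O)CC1 | starting material
2 | allylmagnesium bromide | C=CC[Mg]Br | starting material
3 | bromomagnesium 3‑ethoxy‑1‑(prop‑2‑en‑1‑yl)cyclopent‑2‑en‑1‑olate (racemic) | CCOC1=CC(CC=C)(O[Mg]Br)CC1 | intermediate (not isolated)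
4 | 3‑(prop‑2‑en‑1‑yl)cyclopent‑2‑en‑1‑one | C=CCC1=CC(=O)CC1 | intermediate
5 | (E)‑but‑2‑enal | C/C=C/C=O | starting material
6 | benzenethiol | Sc1ccccc1 | starting material
7 | rac‑3‑(phenylsulfanyl)butanal | CC(CC=O)Sc1ccccc1 | intermediate
8 | dimethyl{[(3R)‑3‑methyl‑3‑(prop‑2‑en‑1‑yl)cyclopent‑1‑en‑1‑yl]oxy}alumane | C[Al](C)OC1=C[C@@](C)(CC=C)CC1 | intermediate (not isolated)
9 | dimethylaluminium (1S)‑1‑[(1S,2R)‑2‑methyl‑5‑oxo‑2‑(prop‑2‑en‑1‑yl)cyclopentyl]‑3‑(phenylsulfanyl)butan‑1‑olate | O=C1CC[C@](C)(CC=C)[C@H]1[C@@H](O[Al](C)C)CC(C)Sc1ccccc1 | intermediate (not isolated)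
10 | (2S,3R)‑3‑methyl‑2‑[(1S)‑3‑(phenylsulfanyl)‑1‑(triethylsilyloxy)butyl]‑3‑(prop‑2‑en‑1‑yl)cyclopentan‑1‑one (epimers at the sulfanyl carbon) | O=C1CC[C@](C)(CC=C)[C@H]1[C@@H](O[Si](CC)(CC)CC)CC(C)Sc1ccccc1 | intermediate
11 | 4‑(benzyloxy)benzoyl chloride | O=C(Cl)c1ccc(OCc2ccccc2)cc1 | starting material
12 | chloromagnesium (1R,2S,3R)‑3‑methyl‑2‑[(1S)‑3‑(phenylsulfanyl)‑1‑(triethylsilyloxy)butyl]‑1‑(propan‑2‑yl)‑3‑(prop‑2‑en‑1‑yl)cyclopentan‑1‑olate | CC(C)[C@]1(O[Mg]Cl)CC[C@](C)(CC=C)[C@H]1[C@@H](O[Si](CC)(CC)CC)CC(C)Sc1ccccc1 | intermediate (not isolated)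
13 | (1R,2S,3R)‑3‑methyl‑2‑[(1S)‑3‑(phenylsulfanyl)‑1‑(triethylsilyloxy)butyl]‑1‑(propan‑2‑yl)‑3‑(prop‑2‑en‑1‑yl)cyclopentyl 4‑(benzyloxy)benzoate | CC(C)[C@]1(OC(=O)c2ccc(OCc3ccccc3)cc2)CC[C@](C)(CC=C)[C@H]1[C@@H](O[Si](CC)(CC)CC)CC(C)Sc1ccccc1 | intermediate
14 | S,S‑diphenylsulfonium triflate of 13 (sulfur on the methyl‑bearing carbon) | CC(C)[C@]1(OC(=O)c2ccc(OCc3ccccc3)cc2)CC[C@](C)(CC=C)[C@H]1[C@@H](O[Si](CC)(CC)CC)CC(C)[S+](c1ccccc1)c1ccccc1.[O-]S(=O)(=O)C(F)(F)F | intermediate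
15 | 1,2,4‑trioxolane (ozonide) of the allyl group of 14 | CC(C)[C@]1(OC(=O)c2ccc(OCc3ccccc3)cc2)CC[C@](C)(CC2OCOO2)[C@H]1[C@@H](O[Si](CC)(CC)CC)CC(C)[S+](c1ccccc1)c1ccccc1.[O-]S(=O)(=O)C(F)(F)F | intermediate (not isolated)
16 | sulfonium triflate with a 2‑oxoethyl arm on the quaternary carbon | CC(C)[C@]1(OC(=O)c2ccc(OCc3ccccc3)cc2)CC[C@](C)(CC=O)[C@H]1[C@@H](O[Si](CC)(CC)CC)CC(C)[S+](c1ccccc1)c1ccccc1.[O-]S(=O)(=O)C(F)(F)F | intermediate
17 | diphenylsulfonium ylide of 16 (carbanion on the methyl‑bearing carbon) | CC(C)[C@]1(OC(=O)c2ccc(OCc3ccccc3)cc2)CC[C@](C)(CC=O)[C@H]1[C@@H](O[Si](CC)(CC)CC)C[C-](C)[S+](c1ccccc1)c1ccccc1 | intermediate (not isolated)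
18 | (8S,9S)‑betaine: seven‑membered ring closed, C‑9 oxide α, C‑8 diphenylsulfonio β | CC(C)[C@]1(OC(=O)c2ccc(OCc3ccccc3)cc2)CC[C@]2(C)C[C@H]([O-])[C@@](C)([S+](c3ccccc3)c3ccccc3)C[C@H](O[Si](CC)(CC)CC)[C@H]21 | intermediate (not isolated)
19 | (1R,4R,5S,6S,8R,9S)‑8,9‑epoxy‑6‑(triethylsilyloxy)daucan‑4‑yl 4‑(benzyloxy)benzoate | CC(C)[C@]1(OC(=O)c2ccc(OCc3ccccc3)cc2)CC[C@]2(C)C[C@@H]3O[C@]3(C)C[C@H](O[Si](CC)(CC)CC)[C@H]21 | intermediate
20 | (1R,4R,5S,6S,8R,9S)‑8,9‑epoxy‑6‑(triethylsilyloxy)daucan‑4‑yl 4‑hydroxybenzoate | CC(C)[C@]1(OC(=O)c2ccc(O)cc2)CC[C@]2(C)C[C@@H]3O[C@]3(C)C[C@H](O[Si](CC)(CC)CC)[C@H]21 | intermediate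
21 | (1R,4R,5S,6S,8R,9S)‑8,9‑epoxy‑6‑hydroxydaucan‑4‑yl 4‑hydroxybenzoate | CC(C)[C@]1(OC(=O)c2ccc(O)cc2)CC[C@]2(C)C[C@@H]3O[C@]3(C)C[C@H](O)[C@H]21 | target

## Step count and risks

Total steps: 9. Longest linear sequence: 8 (steps 1, 3, 4, 5, 6, 7, 8, 9); step 2 is a one‑step side branch.

The three steps most likely to fail:

**Step 7 (ring closure with epoxide formation).** This is the largest risk. The base may enolise the aldehyde instead of forming the ylide, the seven‑membered closure may be slow, and the α‑face outcome rests on a conformational argument that I could not settle with confidence; the β‑epoxide is a real possibility. The fallback sets out from 13 and comes back at 21. The sulfide is oxidised with mCPBA to the phenyl sulfone F1, and ozonolysis gives the sulfonyl aldehyde F2. An intramolecular Julia–Lythgoe reaction (LiN(SiMe3)2, then Ac2O) closes the seven‑membered ring as the β‑acetoxy sulfone F3, and SmI2/HMPA eliminates it to the 8,9‑alkene F4. AcOH/H2O/THF removes the silyl group to give the homoallylic alcohol F5, and VO(acac)2/t‑BuOOH epoxidises syn to the C‑6 hydroxyl to give the epoxy alcohol F6. Hydrogenolysis of the benzyl ether then gives 21.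

**Step 3 (three‑component conjugate addition and aldol).** Enantioselectivity on a cyclopentenone, the reactivity of the aluminium enolate and the two diastereoselections are all uncertain. The sense of induction of the ligand must be confirmed on a test run. The fallback sets out from 4 and comes back at 10. The same copper‑catalysed methylation is quenched with Me3SiCl to give the isolated trimethylsilyl enol ether F7. A Mukaiyama aldol with 7 and BF3·OEt2 (open transition state) gives the hydroxy ketone F8, and Et3SiCl/imidazole gives 10.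

**Step 4 (secondary Grignard on a hindered ketone, then acylation of a very hindered alkoxide).** Reduction or enolisation may compete with addition, and the alkoxide may not acylate. The fallback sets out from aldolate 9 and comes back at 13. The aldolate is quenched with 11 instead of the silyl triflate to give the C‑6 aroyl ester ketone F9. iPrMgCl with LaCl3·2LiCl gives the tertiary alkoxide F10, which passes the aroyl group from O‑6 to O‑4 through a six‑membered ring and gives the less hindered secondary alkoxide F11. Silylation in the flask with Et3SiOTf gives 13.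

## Further compounds

F1 | step 7 | phenyl sulfone of 13 | CC(C)[C@]1(OC(=O)c2ccc(OCc3ccccc3)cc2)CC[C@](C)(CC=C)[C@H]1[C@@H](O[Si](CC)(CC)CC)CC(C)S(=O)(=O)c1ccccc1
F2 | step 7 | sulfonyl aldehyde (2‑oxoethyl arm) | CC(C)[C@]1(OC(=O)c2ccc(OCc3ccccc3)cc2)CC[C@](C)(CC=O)[C@H]1[C@@H](O[Si](CC)(CC)CC)CC(C)S(=O)(=O)c1ccccc1
F3 | step 7 | 9‑acetoxy‑8‑(phenylsulfonyl)‑6‑(triethylsilyloxy)daucan‑4‑yl 4‑(benzyloxy)benzoate (mixture at C‑8 and C‑9) | CC(C)[C@]1(OC(=O)c2ccc(OCc3ccccc3)cc2)CC[C@]2(C)CC(OC(C)=O)C(C)(S(=O)(=O)c3ccccc3)C[C@H](O[Si](CC)(CC)CC)[C@H]21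
F4 | step 7 | (1R,4R,5S,6S)‑6‑(triethylsilyloxy)dauc‑8‑en‑4‑yl 4‑(benzyloxy)benzoate | CC(C)[C@]1(OC(=O)c2ccc(OCc3ccccc3)cc2)CC[C@]2(C)CC=C(C)C[C@H](O[Si](CC)(CC)CC)[C@H]21
F5 | step 7 | (1R,4R,5S,6S)‑6‑hydroxydauc‑8‑en‑4‑yl 4‑(benzyloxy)benzoate | CC(C)[C@]1(OC(=O)c2ccc(OCc3ccccc3)cc2)CC[C@]2(C)CC=C(C)C[C@H](O)[C@H]21
F6 | step 7 | (1R,4R,5S,6S,8R,9S)‑8,9‑epoxy‑6‑hydroxydaucan‑4‑yl 4‑(benzyloxy)benzoate | CC(C)[C@]1(OC(=O)c2ccc(OCc3ccccc3)cc2)CC[C@]2(C)C[C@@H]3O[C@]3(C)C[C@H](O)[C@H]21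
F7 | step 3 | trimethyl{[(3R)‑3‑methyl‑3‑(prop‑2‑en‑1‑yl)cyclopent‑1‑en‑1‑yl]oxy}silane | C[Si](C)(C)OC1=C[C@@](C)(CC=C)CC1
F8 | step 3 | (2S,3R)‑2‑[(1S)‑1‑hydroxy‑3‑(phenylsulfanyl)butyl]‑3‑methyl‑3‑(prop‑2‑en‑1‑yl)cyclopentan‑1‑one | O=C1CC[C@](C)(CC=C)[C@H]1[C@@H](O)CC(C)Sc1ccccc1
F9 | step 4 | (1S)‑1‑[(1S,2R)‑2‑methyl‑5‑oxo‑2‑(prop‑2‑en‑1‑yl)cyclopentyl]‑3‑(phenylsulfanyl)butyl 4‑(benzyloxy)benzoate | O=C1CC[C@](C)(CC=C)[C@H]1[C@@H](OC(=O)c1ccc(OCc2ccccc2)cc1)CC(C)Sc1ccccc1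
F10 | step 4 | chloromagnesium tertiary alkoxide with the aroyl group on O‑6 | CC(C)[C@]1(O[Mg]Cl)CC[C@](C)(CC=C)[C@H]1[C@@H](OC(=O)c1ccc(OCc2ccccc2)cc1)CC(C)Sc1ccccc1
F11 | step 4 | chloromagnesium secondary alkoxide with the aroyl group on O‑4 | CC(C)[C@]1(OC(=O)c2ccc(OCc3ccccc3)cc2)CC[C@](C)(CC=C)[C@H]1[C@@H](O[Mg]Cl)CC(C)Sc1ccccc1
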